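**Overview**

- Cuts: the twelve O–CH3 bonds go first. Ring C is then cut at the three C–C bonds that separate its two O–C=C–H units and its O–C–C–O unit, giving two aryl ethynyl ethers (AB–O–C≡CH, DE–O–C≡CH) and methoxyketene. Each ethynyl ether goes back to a phenol, and the A–O–B and D–O–E bonds are cut as Ullmann couplings.
- Forward order: rings A, B, D and E are bought as benzene rings. A is joined to B and D to E by copper-catalysed ether coupling next to a formyl group, which Dakin oxidation then turns into the phenol oxygen. Each phenol is made into an ethynyl ether, the DE ether and methoxyketene give a cyclobutenone, ring C is built last by benzannulation with the AB ether, and BBr3 frees the thirteen hydroxyls.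
- Enabling feature: going round ring C the carbons read C(O–ring B), C–H, C–OH, C–OH, C(O–ring D), C–H. The two hydroxylated carbons are adjacent, the two aryloxy carbons are meta, and the one bound to the crowded ring B oxygen (flanked on ring B by OH and O–ring A) lies between two C–H carbons. Each oxygenated carbon therefore comes from an ynol ether carbon or a ketene carbon, and no C–O bond has to be made at the hindered centre.
- Stereochemistry: the target has no stereocenter. The only sp3 centre of the route (C4 of the cyclobutenone) is racemic and disappears on aromatization.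

Key step: step 11

Assumption: 2-bromo-4,6-dimethoxybenzaldehyde and 2-bromo-3,4,5-trimethoxybenzaldehyde are taken as purchasable, and the terminal aryl ethynyl ethers are assumed to tolerate brief handling in solution, so each is made fresh from its storable dichlorovinyl ether.

**Route**

Step 1
Reactants: 1 2,4,6-trimethoxybenzaldehyde
Product: 3 2,4,6-trimethoxyphenol, via ring A aryl formate 2 (not isolated)
Conditions: mCPBA, CH2Cl2, 0 °C to rt; aq. NaHCO3 wash; then K2CO3 (cat.), MeOH, rt
Reagents that add atoms: mCPBA, O=C(OO)c1cccc(Cl)c1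
Why: Dakin oxidation in its Baeyer–Villiger form; the two ortho and one para methoxy groups make the aryl group migrate in the peracid adduct, and mild methanolysis of formate 2 frees the phenol.

Step 2
Reactants: 3 2,4,6-trimethoxyphenol; 4 2-bromo-4,6-dimethoxybenzaldehyde
Product: 5 2,4-dimethoxy-6-(2,4,6-trimethoxyphenoxy)benzaldehyde (AB aldehyde)
Conditions: CuI (cat.), picolinic acid (cat.), K3PO4, DMSO, 90 °C, argon
Reagents that add atoms: none
Why: Ullmann diaryl ether coupling with the copper–picolinic acid system established for 2,6-disubstituted phenols and ortho-substituted aryl bromides; the ortho formyl group further activates the C–Br bond and has no enolizable hydrogen.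

Step 3
Reactants: 5 AB aldehyde
Product: 7 2,4-dimethoxy-6-(2,4,6-trimethoxyphenoxy)phenol (AB phenol), via AB aryl formate 6 (not isolated)
Conditions: mCPBA, CH2Cl2, 0 °C to rt; aq. NaHCO3 wash; then K2CO3 (cat.), MeOH, rt
Reagents that add atoms: mCPBA, O=C(OO)c1cccc(Cl)c1
Why: Dakin oxidation; the formyl-bearing ring B has oxygen donors ortho and para to the aldehyde, so the aryl group migrates and the hydroxyl appears on the carbon that carried the formyl group, while the ether links are inert to peracid at this temperature.

Step 4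
Reactants: 7 AB phenol
Product: 8 2-[(E)-1,2-dichloroethenyloxy]-1,5-dimethoxy-3-(2,4,6-trimethoxyphenoxy)benzene (AB dichlorovinyl ether)
Conditions: trichloroethylene, K2CO3, DMF, 70 °C
Reagents that add atoms: trichloroethylene, ClC=C(Cl)Cl
Why: Base-mediated dehydrochlorination of trichloroethylene to dichloroacetylene and anti addition of the phenoxide across it, the standard route to aryl (E)-1,2-dichlorovinyl ethers; the flanked phenoxide only has to attack an unhindered sp carbon.

Step 5
Reactants: 8 AB dichlorovinyl ether
Product: 11 2-ethynyloxy-1,5-dimethoxy-3-(2,4,6-trimethoxyphenoxy)benzene (AB aryl ethynyl ether), via AB chloroethynyl ether 9 (not isolated), via AB lithium acetylide 10 (not isolated)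
Conditions: n-BuLi (2.2 equiv), THF, −78 °C; then MeOH, −78 °C
Reagents that add atoms: none
Why: Vinylic deprotonation and β-elimination to the chloroalkyne, lithium–chlorine exchange to the lithium acetylide and protonation, the usual dichlorovinyl ether route to ynol ethers; at −78 °C the vinylic C–H reacts far faster than any ring C–H next to a methoxy group.

Step 6
Reactants: 12 3,4,5-trimethoxyphenol; 13 2-bromo-3,4,5-trimethoxybenzaldehyde
Product: 14 3,4,5-trimethoxy-2-(3,4,5-trimethoxyphenoxy)benzaldehyde (DE aldehyde)
Conditions: CuI (cat.), picolinic acid (cat.), K3PO4, DMSO, 90 °C, argon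
Reagents that add atoms: none
Why: Ullmann diaryl ether coupling of an unhindered phenol with a bromide that is activated by its ortho formyl group; the catalyst system tolerates the second ortho substituent on the bromide.

Step 7
Reactants: 14 DE aldehyde
Product: 16 3,4,5-trimethoxy-2-(3,4,5-trimethoxyphenoxy)phenol (DE phenol), via DE aryl formate 15 (not isolated)
Conditions: mCPBA, CH2Cl2, 0 °C to rt; aq. NaHCO3 wash; then K2CO3 (cat.), MeOH, rt
Reagents that add atoms: mCPBA, O=C(OO)c1cccc(Cl)c1
Why: Dakin oxidation; the ortho aryloxy and para methoxy groups favour aryl migration, and methanolysis of formate 15 gives the ring D hydroxyl next to the ring E ether.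

Step 8
Reactants: 16 DE phenol
Product: 17 1-[(E)-1,2-dichloroethenyloxy]-3,4,5-trimethoxy-2-(3,4,5-trimethoxyphenoxy)benzene (DE dichlorovinyl ether)
Conditions: trichloroethylene, K2CO3, DMF, 70 °C
Reagents that add atoms: trichloroethylene, ClC=C(Cl)Cl
Why: Same phenoxide addition to dichloroacetylene generated in the flask as in step 4, here on a phenol with only one ortho substituent.

Step 9
Reactants: 17 DE dichlorovinyl ether
Product: 20 1-ethynyloxy-3,4,5-trimethoxy-2-(3,4,5-trimethoxyphenoxy)benzene (DE aryl ethynyl ether), via DE chloroethynyl ether 18 (not isolated), via DE lithium acetylide 19 (not isolated)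
Conditions: n-BuLi (2.2 equiv), THF, −78 °C; then MeOH, −78 °C
Reagents that add atoms: none
Why: Elimination, lithium–chlorine exchange and protonation as in step 5.

Step 10
Reactants: 20 DE aryl ethynyl ether; 21 methoxyacetyl chloride
Product: 23 4-methoxy-3-[3,4,5-trimethoxy-2-(3,4,5-trimethoxyphenoxy)phenoxy]cyclobut-2-en-1-one (racemic), via methoxyketene 22 (not isolated)
Conditions: Et3N (4 equiv), CH2Cl2, 40 °C; 21 (3 equiv) added slowly by syringe pump
Reagents that add atoms: none
Why: Ketene–alkynyl ether (2+2) cycloaddition, the classical route to 3-alkoxycyclobutenones: methoxyketene 22 is kept dilute by slow dehydrochlorination of 21 and is attacked at its carbonyl carbon by the nucleophilic C–H terminus of 20, which puts the aryloxy group at C3 and the methoxy carbon at C4, formed racemic with no control needed.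

Step 11
Reactants: 23 3-aryloxy-4-methoxycyclobutenone; 11 AB aryl ethynyl ether
Product: 28 5-[2,4-dimethoxy-6-(2,4,6-trimethoxyphenoxy)phenoxy]-2-methoxy-3-[3,4,5-trimethoxy-2-(3,4,5-trimethoxyphenoxy)phenoxy]phenol (dodecamethyl ether with a free ring C hydroxyl), via vinylketene 24 (not isolated), via 4-vinylcyclobutenone 25 (not isolated), via dienylketene 26 (not isolated), via cyclohexadienone 27 (not isolated)
Conditions: 11 (2 equiv), toluene, 80 °C then 110 °C, argon; then K2CO3, MeOH, rt
Reagents that add atoms: none
Why: Proposed new method: heating 23 should open it by conrotatory 4π ring opening (methoxy turning outward) to vinylketene 24, whose ketene C=C adds the alkyne of 11 in a (2+2) cycloaddition with the C–H terminus of 11 bonding to the ketene carbonyl carbon to give 25; a second, reversible 4π opening gives dienylketene 26, which closes to dienone 27 by bonding the ketene carbon to the methoxy-bearing terminus, and enolization gives phenol 28. The closest known reaction type is the Danheiser benzannulation of cyclobutenones with alkoxy- and silyloxyacetylenes, which gives resorcinol monoethers by the same cascade; new here are the aryloxy group on the alkyne and the 3-aryloxy-4-methoxy pattern on the cyclobutenone. The transient four-membered ring of 25 is closed by ketene–alkyne (2+2) cycloaddition, and ring C, a six-membered carbocycle, is closed by thermal disrotatory 6π electrocyclization. No stereocenter is kept: the sp3 carbons of 25 and 27 are racemic and vanish on aromatization. The step needs regioselectivity in the (2+2) event, secured by the ynol ether oxygen that makes the C–H carbon the nucleophile and so places the AB oxygen meta to the new hydroxyl and between the two C–H positions, and it needs the ketene to be trapped by the alkyne before it acylates the product phenol, for which 11 is used in excess and any aryl ester is cleaved by the closing methanolysis. An aryl ethynyl ether has no pathway for retro-ene loss of an alkene, and the crowded ring B oxygen lies two atoms away from the bond-forming carbon, so its steric load should not matter.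

Step 12
Reactants: 28 dodecamethyl ether
Product: 29 Pseudopentafuhalol D
Conditions: BBr3 (large excess), CH2Cl2, −78 °C to rt; degassed H2O quench, work-up and chromatography under argon
Reagents that add atoms: none
Why: Lewis acid cleavage of aryl methyl ethers, in which bromide attacks the O-methyl carbon of each borane adduct; the diaryl ether oxygens have no carbon open to SN2 attack and stay intact, and the borate esters are hydrolysed on quenching.

**Compound list**

1 | 2,4,6-trimethoxybenzaldehyde | COc1cc(OC)c(C=O)c(OC)c1 | starting material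
2 | 2,4,6-trimethoxyphenyl formate | O=COc1c(OC)cc(OC)cc1OC | intermediate
3 | 2,4,6-trimethoxyphenol | COc1cc(OC)c(O)c(OC)c1 | intermediate
4 | 2-bromo-4,6-dimethoxybenzaldehyde | O=Cc1c(Br)cc(OC)cc1OC | starting material
5 | 2,4-dimethoxy-6-(2,4,6-trimethoxyphenoxy)benzaldehyde | O=Cc1c(Oc2c(OC)cc(OC)cc2OC)cc(OC)cc1OC | intermediate
6 | 2,4-dimethoxy-6-(2,4,6-trimethoxyphenoxy)phenyl formate | O=COc1c(Oc2c(OC)cc(OC)cc2OC)cc(OC)cc1OC | intermediate
7 | 2,4-dimethoxy-6-(2,4,6-trimethoxyphenoxy)phenol | Oc1c(Oc2c(OC)cc(OC)cc2OC)cc(OC)cc1OC | intermediate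
8 | AB aryl (E)-1,2-dichlorovinyl ether | Cl/C=C(/Cl)Oc1c(Oc2c(OC)cc(OC)cc2OC)cc(OC)cc1OC | intermediate
9 | AB aryl chloroethynyl ether | ClC#COc1c(Oc2c(OC)cc(OC)cc2OC)cc(OC)cc1OC | intermediate
10 | AB lithium aryloxyacetylide | [Li]C#COc1c(Oc2c(OC)cc(OC)cc2OC)cc(OC)cc1OC | intermediate
11 | AB aryl ethynyl ether | C#COc1c(Oc2c(OC)cc(OC)cc2OC)cc(OC)cc1OC | intermediate
12 | 3,4,5-trimethoxyphenol | COc1cc(O)cc(OC)c1OC | starting material
13 | 2-bromo-3,4,5-trimethoxybenzaldehyde | O=Cc1cc(OC)c(OC)c(OC)c1Br | starting material
14 | 3,4,5-trimethoxy-2-(3,4,5-trimethoxyphenoxy)benzaldehyde | O=Cc1cc(OC)c(OC)c(OC)c1Oc1cc(OC)c(OC)c(OC)c1 | intermediate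
15 | 3,4,5-trimethoxy-2-(3,4,5-trimethoxyphenoxy)phenyl formate | O=COc1cc(OC)c(OC)c(OC)c1Oc1cc(OC)c(OC)c(OC)c1 | intermediate
16 | 3,4,5-trimethoxy-2-(3,4,5-trimethoxyphenoxy)phenol | Oc1cc(OC)c(OC)c(OC)c1Oc1cc(OC)c(OC)c(OC)c1 | intermediate
17 | DE aryl (E)-1,2-dichlorovinyl ether | Cl/C=C(/Cl)Oc1cc(OC)c(OC)c(OC)c1Oc1cc(OC)c(OC)c(OC)c1 | intermediate
18 | DE aryl chloroethynyl ether | ClC#COc1cc(OC)c(OC)c(OC)c1Oc1cc(OC)c(OC)c(OC)c1 | intermediate
19 | DE lithium aryloxyacetylide | [Li]C#COc1cc(OC)c(OC)c(OC)c1Oc1cc(OC)c(OC)c(OC)c1 | intermediate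
20 | DE aryl ethynyl ether | C#COc1cc(OC)c(OC)c(OC)c1Oc1cc(OC)c(OC)c(OC)c1 | intermediate
21 | methoxyacetyl chloride | COCC(Cl)=O | starting material
22 | methoxyketene | COC=C=O | intermediate
23 | 3-(DE-aryloxy)-4-methoxycyclobut-2-en-1-one, racemic | COC1C(=O)C=C1Oc1cc(OC)c(OC)c(OC)c1Oc1cc(OC)c(OC)c(OC)c1 | intermediate
24 | vinylketene, 3-(DE-aryloxy)-4-methoxybuta-1,3-dien-1-one, methoxy trans to the ketene-bearing carbon | O=C=C/C(Oc1cc(OC)c(OC)c(OC)c1Oc1cc(OC)c(OC)c(OC)c1)=C/OC | intermediate
25 | 3-(AB-aryloxy)-4-[1-(DE-aryloxy)-2-methoxyvinyl]cyclobut-2-en-1-one, racemic | O=C1C=C(Oc2c(Oc3c(OC)cc(OC)cc3OC)cc(OC)cc2OC)C1/C(Oc1cc(OC)c(OC)c(OC)c1Oc1cc(OC)c(OC)c(OC)c1)=C/OC | intermediate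
26 | dienylketene, 3-(AB-aryloxy)-5-(DE-aryloxy)-6-methoxyhexa-1,3,5-trien-1-one, central C=C cis | O=C=C/C(Oc1c(Oc2c(OC)cc(OC)cc2OC)cc(OC)cc1OC)=C\C(Oc1cc(OC)c(OC)c(OC)c1Oc1cc(OC)c(OC)c(OC)c1)=C\OC | intermediate
27 | 3-(AB-aryloxy)-5-(DE-aryloxy)-6-methoxycyclohexa-2,4-dien-1-one, racemic | O=C1C=C(Oc2c(Oc3c(OC)cc(OC)cc3OC)cc(OC)cc2OC)C=C(Oc2cc(OC)c(OC)c(OC)c2Oc2cc(OC)c(OC)c(OC)c2)C1OC | intermediate
28 | 5-(AB-aryloxy)-2-methoxy-3-(DE-aryloxy)phenol, dodecamethyl ether of the target | Oc1cc(Oc2c(Oc3c(OC)cc(OC)cc3OC)cc(OC)cc2OC)cc(Oc2cc(OC)c(OC)c(OC)c2Oc2cc(OC)c(OC)c(OC)c2)c1OC | intermediate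
29 | Pseudopentafuhalol D | Oc1cc(O)c(Oc2cc(O)cc(O)c2Oc2cc(O)c(O)c(Oc3cc(O)c(O)c(O)c3Oc3cc(O)c(O)c(O)c3)c2)c(O)c1 | target

**Step count and risks**

Total steps: 12. Longest linear sequence: 7 steps (steps 1–5, 11, 12; the branch through steps 6–10, 11, 12 is equally long).

Steps most likely to fail:

1. Step 11 (benzannulation). The vinylketene may dimerize, re-close, or acylate the product phenol faster than it adds the weakly nucleophilic aryloxyacetylene. The second ring opening of the 3-aryloxy-4-vinylcyclobutenone may stall, or the ethynyl ether may oligomerize on heating. The fallback uses only known chemistry, buys ring C and sets out from phenols 7 and 16. The phenoxide of 7 (Cs2CO3, DMF, 80 °C) would displace the para fluorine of purchased 2,4-difluoro-6-methoxybenzaldehyde (O=Cc1c(F)cc(F)cc1OC) by nucleophilic aromatic substitution, attack by the bulky nucleophile being expected at the unhindered position, to give 4-(AB-aryloxy)-2-fluoro-6-methoxybenzaldehyde F1. A second substitution of the ortho fluorine by the phenoxide of 16 (Cs2CO3, DMSO, 110 °C) would give 2-(DE-aryloxy)-4-(AB-aryloxy)-6-methoxybenzaldehyde F2. Dakin oxidation as in step 3 (mCPBA, then K2CO3 in MeOH) would pass through the aryl formate F3 to the phenol F4, an isomer of 28 in which the free hydroxyl and the methoxy group of ring C have changed places. BBr3 under the conditions of step 12 would convert F4 into 29, where the fallback rejoins the route.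

2. Step 10 (cyclobutenone formation). Methoxyketene may dimerize or polymerize faster than it is captured by the aryl ynol ether, which is less nucleophilic than an alkyl ynol ether, and the acid-sensitive ynol ether may be degraded by the ammonium salt. The fallback replaces the ketene by a more electrophilic keteniminium ion that does not dimerize, and sets out from 20. Purchased 2-methoxy-N,N-dimethylacetamide (COCC(=O)N(C)C) with Tf2O and 2,4,6-collidine in CH2Cl2 would give N,N-dimethyl(methoxy)keteniminium triflate F5. This should add 20 in a keteniminium–alkyne (2+2) cycloaddition with the same regiochemistry to give the cyclobuteniminium triflate F6, and hydrolysis with aqueous NaHCO3 would give cyclobutenone 23, where the route continues.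

3. Step 12 (global demethylation). Cleavage of the twelve ethers may stop short, and the electron-rich polyphenol with its two pyrogallol-type rings may oxidize in air during isolation. The fallback sets out from 28 and changes the isolation strategy. The crude BBr3 product would not be isolated but acetylated at once (Ac2O, pyridine) to the tridecaacetate F7, which is stable, can be chromatographed and can be separated from partly methylated material. Transesterification of F7 with degassed methanolic HCl under argon would then release 29.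

**Further compounds**

F1 | step 11 | 4-[2,4-dimethoxy-6-(2,4,6-trimethoxyphenoxy)phenoxy]-2-fluoro-6-methoxybenzaldehyde | O=Cc1c(F)cc(Oc2c(Oc3c(OC)cc(OC)cc3OC)cc(OC)cc2OC)cc1OC
F2 | step 11 | 4-(AB-aryloxy)-2-(DE-aryloxy)-6-methoxybenzaldehyde | O=Cc1c(Oc2cc(OC)c(OC)c(OC)c2Oc2cc(OC)c(OC)c(OC)c2)cc(Oc2c(Oc3c(OC)cc(OC)cc3OC)cc(OC)cc2OC)cc1OC
F3 | step 11 | 4-(AB-aryloxy)-2-(DE-aryloxy)-6-methoxyphenyl formate | O=COc1c(Oc2cc(OC)c(OC)c(OC)c2Oc2cc(OC)c(OC)c(OC)c2)cc(Oc2c(Oc3c(OC)cc(OC)cc3OC)cc(OC)cc2OC)cc1OC
F4 | step 11 | 4-(AB-aryloxy)-2-(DE-aryloxy)-6-methoxyphenol, isomer of 28 | Oc1c(Oc2cc(OC)c(OC)c(OC)c2Oc2cc(OC)c(OC)c(OC)c2)cc(Oc2c(Oc3c(OC)cc(OC)cc3OC)cc(OC)cc2OC)cc1OC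
F5 | step 10 | N,N-dimethyl(methoxy)keteniminium triflate | COC=C=[N+](C)C.[O-]S(=O)(=O)C(F)(F)F
F6 | step 10 | 3-(DE-aryloxy)-4-methoxy-N,N-dimethylcyclobut-2-en-1-iminium triflate | COC1C(=[N+](C)C)C=C1Oc1cc(OC)c(OC)c(OC)c1Oc1cc(OC)c(OC)c(OC)c1.[O-]S(=O)(=O)C(F)(F)F
F7 | step 12 | Pseudopentafuhalol D tridecaacetate | CC(=O)Oc1cc(OC(C)=O)c(Oc2cc(OC(C)=O)cc(OC(C)=O)c2Oc2cc(OC(C)=O)c(OC(C)=O)c(Oc3cc(OC(C)=O)c(OC(C)=O)c(OC(C)=O)c3Oc3cc(OC(C)=O)c(OC(C)=O)c(OC(C)=O)c3)c2)c(OC(C)=O)c1
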